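The numbering is: C1 methyl-bearing fusion carbon, C2, C3, C4 carbinol carbon, C5 fusion CH, C6 ester carbon, C7, C8/C9 epoxide carbons, C10. The route rests on cutting C1–C10. C1 is the β-carbon of the five-membered-ring enone C4(=O)–C5=C1 and C8–C9=C10 can be a tertiary allylsilane, so one Lewis-acid-mediated intramolecular Sakurai addition joins C10 to C1, closes the seven-membered ring, creates quaternary C1 and the trans C1/C5 fusion, and leaves the C8=C9 alkene for the epoxide. The precursor is a 3-methylcyclopentenone carrying at C5 a C6 silyloxy carbinol tethered through C7 to the allylsilane; its (6S) centre steers C1 and is inverted later by oxidation and reduction.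

Key step: step 10

Remark on the chemistry: under allylic 1,3-strain control the ring closure leaves the C1 methyl trans to the C6 oxygen (syn to H6), whereas the target has them cis; the cyclisation is therefore run on the (6S)-silyl ether, which gives (1R), and C6 is inverted after ring closure (steps 13 and 14). β is the face of the bicycle that bears the C1 methyl, α the opposite face; the allylsilane carries Et3Si.

Step 1
Reactants: 1 3-methylcyclopent-2-en-1-one
Product: 3 2-bromo-3-methylcyclopent-2-en-1-one, via 2,3-dibromo-3-methylcyclopentan-1-one 2 (not isolated)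
Conditions: Br2, CH2Cl2, 0 °C; then Et3N, 0 °C → rt
Reagents that add atoms: bromine, BrBr
Why: Bromine addition across the enone followed by amine-induced E1cB loss of HBr (α-bromination of an enone by addition–elimination) should return the conjugated 2-bromo enone.

Step 2
Reactants: 3 2-bromo-3-methylcyclopent-2-en-1-one
Product: 4 6-bromo-7-methyl-1,4-dioxaspiro[4.4]non-6-ene
Conditions: HOCH2CH2OH, p-TsOH·H2O (cat.), benzene, reflux, Dean–Stark
Reagents that add atoms: ethylene glycol, OCCO
Why: Acid-catalysed ketalisation with azeotropic removal of water masks the carbonyl, and the α-bromine should keep the double bond from migrating out of its position next to the ketal carbon.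

Step 3
Reactants: 5 but-2-yn-1-ol
Product: 6 (Z)-3-(triethylsilyl)but-2-en-1-ol
Conditions: Et3SiH, [Cp*Ru(MeCN)3]PF6 (1 mol%), CH2Cl2, 0 °C → rt
Reagents that add atoms: triethylsilane, CC[SiH](CC)CC
Why: Cationic ruthenium-catalysed trans-hydrosilylation of a propargylic alcohol should place silicon on the alkyne carbon remote from the hydroxyl, and the alkene geometry is of no consequence because that carbon becomes a racemic quaternary centre in step 4.

Step 4
Reactants: 6 (Z)-3-(triethylsilyl)but-2-en-1-ol; 7 triethyl orthoacetate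
Product: 9 ethyl 3-methyl-3-(triethylsilyl)pent-4-enoate (racemic), via 1-ethoxy-1-[(Z)-3-(triethylsilyl)but-2-enyloxy]ethene 8 (not isolated)
Conditions: EtCO2H (cat.), neat in 7, 140 °C, EtOH distilled off
Reagents that add atoms: none
Why: Johnson–Claisen rearrangement, in which the mixed ketene acetal undergoes a [3,3]-sigmatropic shift that forms C7–C8 and delivers the tertiary allylsilane with its terminal vinyl group; C8 is racemic, which is harmless because it becomes sp2 in step 10.

Step 5
Reactants: 9 ethyl 3-methyl-3-(triethylsilyl)pent-4-enoate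
Product: 10 N-methoxy-N,3-dimethyl-3-(triethylsilyl)pent-4-enamide
Conditions: MeNH(OMe)·HCl, i-PrMgCl, THF, −20 → 0 °C
Reagents that add atoms: N,O-dimethylhydroxylamine hydrochloride, CNOC.Cl
Why: Aminolysis of the ester by the chloromagnesium amide of N,O-dimethylhydroxylamine (Weinreb amide formation) should proceed at the unbranched carbonyl and leave the allylsilane untouched.

Step 6
Reactants: 4 6-bromo-7-methyl-1,4-dioxaspiro[4.4]non-6-ene; 10 N-methoxy-N,3-dimethyl-3-(triethylsilyl)pent-4-enamide
Product: 12 3-methyl-1-(7-methyl-1,4-dioxaspiro[4.4]non-6-en-6-yl)-3-(triethylsilyl)pent-4-en-1-one, via (7-methyl-1,4-dioxaspiro[4.4]non-6-en-6-yl)lithium 11 (not isolated)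
Conditions: 4, n-BuLi, THF, −78 °C; then 10, −78 → 0 °C; aq. NH4Cl
Reagents that add atoms: none
Why: Bromine–lithium exchange gives the α-ketovinyl anion equivalent, and its acylation by the Weinreb amide (ketone synthesis without over-addition) should form the C5–C6 bond.

Step 7
Reactants: 12 3-methyl-1-(7-methyl-1,4-dioxaspiro[4.4]non-6-en-6-yl)-3-(triethylsilyl)pent-4-en-1-one
Product: 13 (1S)-3-methyl-1-(7-methyl-1,4-dioxaspiro[4.4]non-6-en-6-yl)-3-(triethylsilyl)pent-4-en-1-ol (mixture of C8 epimers)
Conditions: (R)-Me-CBS oxazaborolidine [(R)-1-methyl-3,3-diphenyltetrahydro-1H,3H-pyrrolo[1,2-c][1,3,2]oxazaborole] (20 mol%), catecholborane, toluene, −78 °C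
Reagents that add atoms: none
Why: Corey–Bakshi–Shibata reduction in which the fully substituted, ketal-flanked alkenyl group acts as the large substituent and the CH2 chain as the small one, so the (R)-catalyst should give the (S)-carbinol at C6, while catecholborane at low temperature should spare the vinyl group.

Step 8
Reactants: 13 (1S)-3-methyl-1-(7-methyl-1,4-dioxaspiro[4.4]non-6-en-6-yl)-3-(triethylsilyl)pent-4-en-1-ol
Product: 14 tert-butyl{[(1S)-3-methyl-1-(7-methyl-1,4-dioxaspiro[4.4]non-6-en-6-yl)-3-(triethylsilyl)pent-4-en-1-yl]oxy}dimethylsilane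
Conditions: TBSOTf, 2,6-lutidine, CH2Cl2, −78 °C
Reagents that add atoms: tert-butyldimethylsilyl trifluoromethanesulfonate, CC(C)(C)[Si](C)(C)OS(=O)(=O)C(F)(F)F
Why: Silyl ether protection with the silyl triflate and a hindered pyridine base should silylate the crowded secondary allylic alcohol at low temperature without touching the allylsilane or the C6 configuration.

Step 9
Reactants: 14 tert-butyl{[(1S)-3-methyl-1-(7-methyl-1,4-dioxaspiro[4.4]non-6-en-6-yl)-3-(triethylsilyl)pent-4-en-1-yl]oxy}dimethylsilane
Product: 15 2-[(1S)-1-(tert-butyldimethylsilyloxy)-3-methyl-3-(triethylsilyl)pent-4-en-1-yl]-3-methylcyclopent-2-en-1-one (mixture of C8 epimers)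
Conditions: pyridinium p-toluenesulfonate (cat.), acetone/H2O, 40 °C
Reagents that add atoms: water, O
Why: Acid-catalysed hydrolysis of the allylic dioxolane is fast under a weak acid, so the enone should be unmasked while the secondary silyl ether and the protodesilylation-prone tertiary allylsilane stay intact.

Step 10
Reactants: 15 2-[(1S)-1-(tert-butyldimethylsilyloxy)-3-methyl-3-(triethylsilyl)pent-4-en-1-yl]-3-methylcyclopent-2-en-1-one
Product: 17 (3aS,4S,8aR)-4-(tert-butyldimethylsilyloxy)-6,8a-dimethyl-2,3a,4,5,8,8a-hexahydroazulen-3(1H)-one, via chloro(ethyl)aluminium enolate 16 (not isolated)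
Conditions: EtAlCl2 (2 equiv), toluene, −78 → 0 °C; aq. NH4Cl
Reagents that add atoms: none
Why: EtAlCl2 binds the C4 carbonyl and the terminal carbon C10 of the tertiary allylsilane adds to the enone β-carbon C1, after which the β-silyl cation at C8 loses its silyl group to chloride, so the new alkene sits at C8=C9 (necessarily cis in the ring) and both C8 epimers of 15 converge on one product. The closest known reaction type is the intramolecular Hosomi–Sakurai conjugate allylation of cyclic enones, which is established for seven-membered ring formation and for β,β-disubstituted enones that give quaternary carbons. The C1–C10 bond closes the seven-membered ring by a 7-endo-trig attack, both alkene carbons of the enone (C5 and C1) ending up inside the new ring. C1 is controlled by C6: allylic 1,3-strain keeps the small C6–H on the side of the C1 methyl, so the silyloxy group lies near the enone plane on the carbonyl side (equatorial in a chair-like transition state) and the C7 tether hangs from one face, from which C10 bonds to C1; the methyl thus ends syn to H6 and trans to the C6 oxygen, and the (6S)-ether gives (1R). C5 is set when enolate 16 is protonated on quench along the axial direction, on the face opposite the adjacent axial C1 methyl, which should give the trans fusion (5S). The step needs this face selectivity together with 1,4- rather than 1,2-addition and no protodesilylation: the first rests on the single C6 stereocentre next to the enone, the second on the pairing of a strong Lewis acid with a soft π-nucleophile, and the third on EtAlCl2 acting as a proton scavenger, while the near-in-plane C6–O bond of 16 is poorly aligned for β-elimination.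

Step 11
Reactants: 17 (3aS,4S,8aR)-4-(tert-butyldimethylsilyloxy)-6,8a-dimethyl-2,3a,4,5,8,8a-hexahydroazulen-3(1H)-one
Product: 18 (3R,3aS,4S,8aR)-4-(tert-butyldimethylsilyloxy)-6,8a-dimethyl-3-(propan-2-yl)-1,2,3,3a,4,5,8,8a-octahydroazulen-3-ol
Conditions: i-PrMgCl, CeCl3, THF, −78 °C
Reagents that add atoms: isopropylmagnesium chloride, CC(C)[Mg]Cl
Why: 1,2-Addition of the weakly basic organocerium reagent, which suppresses enolisation and with it β-elimination of the silyloxy group, should occur on the α-face of the C4 carbonyl, opposite the angular methyl, to give the 4β-hydroxy-4α-isopropyl carbinol (4R).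

Step 12
Reactants: 18 (3R,3aS,4S,8aR)-4-(tert-butyldimethylsilyloxy)-6,8a-dimethyl-3-(propan-2-yl)-1,2,3,3a,4,5,8,8a-octahydroazulen-3-ol
Product: 19 (3R,3aS,4S,8aR)-6,8a-dimethyl-3-(propan-2-yl)-1,2,3,3a,4,5,8,8a-octahydroazulene-3,4-diol
Conditions: Bu4NF, THF, rt → 40 °C
Reagents that add atoms: none
Why: Fluoride-mediated desilylation cleaves the Si–O bond of the secondary ether and should leave the alkene, the tertiary alcohol and every stereocentre unchanged.

Step 13
Reactants: 19 (3R,3aS,4S,8aR)-6,8a-dimethyl-3-(propan-2-yl)-1,2,3,3a,4,5,8,8a-octahydroazulene-3,4-diol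
Product: 20 (3R,3aR,8aR)-3-hydroxy-6,8a-dimethyl-3-(propan-2-yl)-2,3,3a,5,8,8a-hexahydroazulen-4(1H)-one
Conditions: Dess–Martin periodinane (1,1,1-triacetoxy-1,1-dihydro-1,2-benziodoxol-3(1H)-one), NaHCO3, CH2Cl2, 0 °C
Reagents that add atoms: none
Why: Dess–Martin oxidation of the only oxidisable (secondary) hydroxyl under buffered, non-basic conditions should avoid epimerisation at C5, retro-aldol cleavage and migration of the C8=C9 alkene into conjugation.

Step 14
Reactants: 20 (3R,3aR,8aR)-3-hydroxy-6,8a-dimethyl-3-(propan-2-yl)-2,3,3a,5,8,8a-hexahydroazulen-4(1H)-one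
Product: 21 (3R,3aS,4R,8aR)-6,8a-dimethyl-3-(propan-2-yl)-1,2,3,3a,4,5,8,8a-octahydroazulene-3,4-diol
Conditions: LiBH(s-Bu)3, THF, −78 °C; aq. NH4Cl
Reagents that add atoms: none
Why: Steric approach control in a bulky trialkylborohydride reduction, since the β-face of the C6 carbonyl is screened by the syn-axial C1 methyl and the C4 oxygen, so hydride should enter from the α-face and give the axial 6β-alcohol (6R), a net inversion of C6.

Step 15
Reactants: 21 (3R,3aS,4R,8aR)-6,8a-dimethyl-3-(propan-2-yl)-1,2,3,3a,4,5,8,8a-octahydroazulene-3,4-diol; 22 4-acetoxybenzoic acid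
Product: 24 (3R,3aS,4R,8aR)-3-hydroxy-6,8a-dimethyl-3-(propan-2-yl)-1,2,3,3a,4,5,8,8a-octahydroazulen-4-yl 4-acetoxybenzoate, via 4-acetoxybenzoyl chloride 23 (not isolated)
Conditions: 22, (COCl)2, DMF (cat.), CH2Cl2, 0 °C → rt, evaporate; then 21, Et3N, 4-(dimethylamino)pyridine, CH2Cl2, rt → 40 °C
Reagents that add atoms: none
Why: Acid chloride formation and 4-(dimethylamino)pyridine-catalysed acylation should esterify the secondary 6β-hydroxyl, the tertiary C4 hydroxyl being too hindered to compete.

Step 16
Reactants: 24 (3R,3aS,4R,8aR)-3-hydroxy-6,8a-dimethyl-3-(propan-2-yl)-1,2,3,3a,4,5,8,8a-octahydroazulen-4-yl 4-acetoxybenzoate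
Product: 25 (3R,3aS,4R,6R,7S,8aR)-6,7-epoxy-3-hydroxy-6,8a-dimethyl-3-(propan-2-yl)decahydroazulen-4-yl 4-acetoxybenzoate
Conditions: m-CPBA, NaHCO3, CH2Cl2, 0 °C
Reagents that add atoms: 3-chloroperoxybenzoic acid, OOC(=O)c1cccc(Cl)c1
Why: Prilezhaev epoxidation of the only alkene, whose β-face is covered by the C1 methyl and the axial 6β-aroyloxy group, so the peracid should add from the α-face and set C8 (R) and C9 (S).

Step 17
Reactants: 25 (3R,3aS,4R,6R,7S,8aR)-6,7-epoxy-3-hydroxy-6,8a-dimethyl-3-(propan-2-yl)decahydroazulen-4-yl 4-acetoxybenzoate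
Product: 26 (3R,3aS,4R,6R,7S,8aR)-6,7-epoxy-3-hydroxy-6,8a-dimethyl-3-(propan-2-yl)decahydroazulen-4-yl 4-hydroxybenzoate
Conditions: pyrrolidine, CH2Cl2, 0 °C → rt
Reagents that add atoms: none
Why: Aminolysis of the activated aryl acetate is far faster than attack on the hindered secondary benzoate or the trisubstituted epoxide, so only the phenol should be released.

Compound list
1 | 3-methylcyclopent-2-en-1-one | CC1=CC(=O)CC1 | starting material
2 | 2,3-dibromo-3-methylcyclopentan-1-one (not isolated) | CC1(Br)CCC(=O)C1Br | intermediate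
3 | 2-bromo-3-methylcyclopent-2-en-1-one | CC1=C(Br)C(=O)CC1 | intermediate
4 | 6-bromo-7-methyl-1,4-dioxaspiro[4.4]non-6-ene | CC1=C(Br)C2(CC1)OCCO2 | intermediate
5 | but-2-yn-1-ol | CC#CCO | starting material
6 | (Z)-3-(triethylsilyl)but-2-en-1-ol | OC/C=C(/C)[Si](CC)(CC)CC | intermediate
7 | triethyl orthoacetate | CCOC(C)(OCC)OCC | starting material
8 | 1-ethoxy-1-[(Z)-3-(triethylsilyl)but-2-enyloxy]ethene (not isolated) | C=C(OCC)OC/C=C(/C)[Si](CC)(CC)CC | intermediate
9 | ethyl 3-methyl-3-(triethylsilyl)pent-4-enoate (racemic) | CCOC(=O)CC(C)(C=C)[Si](CC)(CC)CC | intermediate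
10 | N-methoxy-N,3-dimethyl-3-(triethylsilyl)pent-4-enamide (racemic) | CON(C)C(=O)CC(C)(C=C)[Si](CC)(CC)CC | intermediate
11 | (7-methyl-1,4-dioxaspiro[4.4]non-6-en-6-yl)lithium (not isolated) | [Li]C1=C(C)CCC12OCCO2 | intermediate
12 | 3-methyl-1-(7-methyl-1,4-dioxaspiro[4.4]non-6-en-6-yl)-3-(triethylsilyl)pent-4-en-1-one (racemic) | C=CC(C)([Si](CC)(CC)CC)CC(=O)C1=C(C)CCC12OCCO2 | intermediate
13 | (1S)-3-methyl-1-(7-methyl-1,4-dioxaspiro[4.4]non-6-en-6-yl)-3-(triethylsilyl)pent-4-en-1-ol (C8 epimers) | C=CC(C)([Si](CC)(CC)CC)C[C@H](O)C1=C(C)CCC12OCCO2 | intermediate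
14 | tert-butyl{[(1S)-3-methyl-1-(7-methyl-1,4-dioxaspiro[4.4]non-6-en-6-yl)-3-(triethylsilyl)pent-4-en-1-yl]oxy}dimethylsilane (C8 epimers) | C=CC(C)([Si](CC)(CC)CC)C[C@H](O[Si](C)(C)C(C)(C)C)C1=C(C)CCC12OCCO2 | intermediate
15 | 2-[(1S)-1-(tert-butyldimethylsilyloxy)-3-methyl-3-(triethylsilyl)pent-4-en-1-yl]-3-methylcyclopent-2-en-1-one (C8 epimers; key-step precursor) | C=CC(C)([Si](CC)(CC)CC)C[C@H](O[Si](C)(C)C(C)(C)C)C1=C(C)CCC1=O | intermediate
16 | chloro(ethyl)aluminium enolate of 17 (C4–O–Al, C4=C5; not isolated) | CC[Al](Cl)OC1=C2[C@@H](O[Si](C)(C)C(C)(C)C)CC(C)=CC[C@@]2(C)CC1 | intermediate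
17 | (3aS,4S,8aR)-4-(tert-butyldimethylsilyloxy)-6,8a-dimethyl-2,3a,4,5,8,8a-hexahydroazulen-3(1H)-one (1R,5S,6S in the overview numbering; trans-fused, C4 ketone, 6α-silyloxy, C8=C9 alkene; key-step product) | O=C1CC[C@]2(C)CC=C(C)C[C@H](O[Si](C)(C)C(C)(C)C)[C@H]21 | intermediate
18 | (3R,3aS,4S,8aR)-4-(tert-butyldimethylsilyloxy)-6,8a-dimethyl-3-(propan-2-yl)-1,2,3,3a,4,5,8,8a-octahydroazulen-3-ol | CC(C)[C@]1(O)CC[C@]2(C)CC=C(C)C[C@H](O[Si](C)(C)C(C)(C)C)[C@H]21 | intermediate
19 | (3R,3aS,4S,8aR)-6,8a-dimethyl-3-(propan-2-yl)-1,2,3,3a,4,5,8,8a-octahydroazulene-3,4-diol (4β,6α-diol) | CC(C)[C@]1(O)CC[C@]2(C)CC=C(C)C[C@H](O)[C@H]21 | intermediate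
20 | (3R,3aR,8aR)-3-hydroxy-6,8a-dimethyl-3-(propan-2-yl)-2,3,3a,5,8,8a-hexahydroazulen-4(1H)-one | CC(C)[C@]1(O)CC[C@]2(C)CC=C(C)CC(=O)[C@H]21 | intermediate
21 | (3R,3aS,4R,8aR)-6,8a-dimethyl-3-(propan-2-yl)-1,2,3,3a,4,5,8,8a-octahydroazulene-3,4-diol (4β,6β-diol) | CC(C)[C@]1(O)CC[C@]2(C)CC=C(C)C[C@@H](O)[C@H]21 | intermediate
22 | 4-acetoxybenzoic acid | CC(=O)Oc1ccc(cc1)C(=O)O | starting material
23 | 4-acetoxybenzoyl chloride (not isolated) | CC(=O)Oc1ccc(cc1)C(Cl)=O | intermediate
24 | (3R,3aS,4R,8aR)-3-hydroxy-6,8a-dimethyl-3-(propan-2-yl)-1,2,3,3a,4,5,8,8a-octahydroazulen-4-yl 4-acetoxybenzoate | CC(C)[C@]1(O)CC[C@]2(C)CC=C(C)C[C@@H](OC(=O)c3ccc(OC(C)=O)cc3)[C@H]21 | intermediate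
25 | (3R,3aS,4R,6R,7S,8aR)-6,7-epoxy-3-hydroxy-6,8a-dimethyl-3-(propan-2-yl)decahydroazulen-4-yl 4-acetoxybenzoate (8α,9α-epoxide) | CC(C)[C@]1(O)CC[C@]2(C)C[C@@H]3O[C@]3(C)C[C@@H](OC(=O)c3ccc(OC(C)=O)cc3)[C@H]21 | intermediate
26 | (3R,3aS,4R,6R,7S,8aR)-6,7-epoxy-3-hydroxy-6,8a-dimethyl-3-(propan-2-yl)decahydroazulen-4-yl 4-hydroxybenzoate (1R,4R,5S,6R,8R,9S in the overview numbering; CNP0163817.3) | CC(C)[C@]1(O)CC[C@]2(C)C[C@@H]3O[C@]3(C)C[C@@H](OC(=O)c3ccc(O)cc3)[C@H]21 | target

Total step count: 17.
Longest linear sequence: 15 steps (steps 3 to 17, from but-2-yn-1-ol 5).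

Steps most likely to fail

1. Step 10. The attack on C1 may lose face control (reaction through the conformer with the silyloxy group beside the C1 methyl), the enolate may be protonated on the methyl face, or the tertiary allylsilane may be protodesilylated before ring closure. The fallback runs the cyclisation on the free C6 alcohol, where a covalent aluminium alkoxide chelated to the C4 carbonyl fixes the C6–O bond in the enone plane and activates the enone from within. It sets out from 13: ketal hydrolysis (pyridinium p-toluenesulfonate, acetone/H2O) would give the hydroxy enone 2-[(1S)-1-hydroxy-3-methyl-3-(triethylsilyl)pent-4-en-1-yl]-3-methylcyclopent-2-en-1-one F1. EtAlCl2 (2.2 equiv, toluene, −78 → 0 °C) would then form the chloroaluminium alkoxide and close the ring to the hydroxy ketone (3aS,4S,8aR)-4-hydroxy-6,8a-dimethyl-2,3a,4,5,8,8a-hexahydroazulen-3(1H)-one F2. Chelation-controlled addition of excess i-PrMgCl/CeCl3 to F2 would give diol 19, where the fallback comes back to the route.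

2. Step 14. Hydride may be delivered from the β-face (for instance through the lithium alkoxide of the C4 hydroxyl), or the β-hydroxy ketone may open by retro-aldol cleavage, so that the 6α-alcohol or cleaved material is returned. The fallback inverts C6 by substitution instead of by redox: it sets out from diol 19, and Mitsunobu esterification with acid 22 (PPh3, diisopropyl azodicarboxylate, toluene, 0 °C → rt) would give ester 24 directly with inversion at C6, in place of steps 13 to 15; no new compound arises (F0).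

3. Step 11. The hindered ketone may be enolised (followed by β-elimination of the silyloxy group), or the isopropyl reagent may transfer a β-hydride in place of adding. The fallback installs the isopropyl group in two operations from 17: isopropenylmagnesium bromide/CeCl3 (THF, −78 °C), which carries no transferable β-hydride, would give the isopropenyl carbinol (3S,3aS,4S,8aR)-4-(tert-butyldimethylsilyloxy)-6,8a-dimethyl-3-(prop-1-en-2-yl)-1,2,3,3a,4,5,8,8a-octahydroazulen-3-ol F3. Hydrogenation with RhCl(PPh3)3/H2 (benzene, 1 atm), which reduces the 1,1-disubstituted alkene but not the trisubstituted ring alkene, would then return 18.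

Further compounds
F1 | step 10 | 2-[(1S)-1-hydroxy-3-methyl-3-(triethylsilyl)pent-4-en-1-yl]-3-methylcyclopent-2-en-1-one | C=CC(C)([Si](CC)(CC)CC)C[C@H](O)C1=C(C)CCC1=O
F2 | step 10 | (3aS,4S,8aR)-4-hydroxy-6,8a-dimethyl-2,3a,4,5,8,8a-hexahydroazulen-3(1H)-one | O=C1CC[C@]2(C)CC=C(C)C[C@H](O)[C@H]21
F0 | step 14 | none | none
F3 | step 11 | (3S,3aS,4S,8aR)-4-(tert-butyldimethylsilyloxy)-6,8a-dimethyl-3-(prop-1-en-2-yl)-1,2,3,3a,4,5,8,8a-octahydroazulen-3-ol | C=C(C)[C@]1(O)CC[C@]2(C)CC=C(C)C[C@H](O[Si](C)(C)C(C)(C)C)[C@H]21
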